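## The problem

Iridal is a monocyclic triterpenoid aldehyde. Positions are numbered here as C1 (formyl carbon), C2 (its α carbon), C3–C5 (hydroxypropyl arm, counted from the hydroxyl), C6 (ring methine), C7 (alkylidene ring carbon), C8, C9, C10 (carbinol), C11 (quaternary) and C12 onward (chain). One cyclohexane (C6–C11) carries the 3-hydroxypropyl arm at C6, a tetrasubstituted (Z)-alkylidene propanal at C7=C2 with the formyl group on the C6 side, a tertiary carbinol at C10 and an all-carbon quaternary centre at C11 that bears the (3E,7E)-homofarnesyl chain. The three stereocentres C6 (R), C10 (S) and C11 (S) are contiguous, and C10 and C11 are both fully substituted, so neither can be set by enolate or hydride chemistry. C6 is an ordinary tertiary centre that an auxiliary can set, and it can steer the other two only if it is tied to them rigidly. C7 is sp2 in the target but can be carried as a carbinol, a sacrificial fourth stereocentre next to C6. The fragile elements are the enal (geometry, conjugate addition, γ-deprotonation that would epimerise C6), the tertiary alcohol (it closes a tetrahydrofuran onto any leaving group at C13) and the skipped triene (no strong acid, carbenoids or dissolving metals). The enabling feature is that C10 and C11 are adjacent and both are acceptor carbons when C10 is written as a methyl ketone and C11 as the β carbon of a C11=C12–C13 enoate, so a one-electron reductant can reverse the polarity of C10 and join them. Because the C7 oxygen and the C12 arm are cis-1,3 on the ring, that oxygen can also serve as the alkoxy group of the enoate, which turns the acceptor into a six-membered unsaturated lactone.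

## Retrosynthesis

**Enal (39 ⇒ 38 ⇒ 36 ⇒ 35 ⇒ 34).** Iridal 39 is the bis-silyl ether 38 after fluoride treatment. The enal is taken apart at C2–C1, C2–CH3 and C7=C2, going back through alkenyl bromide 36 and gem-dibromide 35 to ketone 34. Direct olefination of 34 with a phosphonate or silyl reagent would leave the geometry of a tetrasubstituted alkene to chance. The dibromide turns geometry into site selectivity, because one bromine faces the branched C6 and the other faces the C8 methylene. The forward steps need palladium to insert into the C–Br bond remote from C6 and the later lithium–bromine exchange to retain configuration.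

**Chain (34 ⇒ 33 ⇒ 22 + 29).** The C13–C14 bond between an sp3 and an sp2 carbon is cut, which points to a B-alkyl Suzuki–Miyaura coupling of alkyl iodide 22 with alkenyl iodide 29. A Wittig disconnection at C14=C15 would give poor E control at a trisubstituted alkene, and carrying the triene from the start would make the route linear. The cut divides the target into a C16 ring fragment and a C14 chain. The forward reaction needs an alkyl metal generated next to a quaternary carbon, so the C7 hydroxyl is masked as a trimethylsilyl ether that falls off in the work-up to give 33.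

**Alkenyl iodide (29 ⇒ 27 ⇒ 26 ⇒ 23 + 24).** The C15 methyl and the C14 iodine come from carboalumination–iodination of alkyne 27. Alkyne 27 comes from silyl alkyne 26, formed at C16–C17 from 1-(trimethylsilyl)propyne 23 and geranyl bromide 24. The E alkene of 24 is bought, and the new one is set by syn carbometalation.

**Functional-group stage (22 ⇒ 21 ⇒ 20 ⇒ 19 ⇒ 18).** No skeletal bond is cut here. Iodide 22 comes from iodo alcohol 21 and diol 20, and the diol is the reduction product of lactone 19, which frees the C13 and C7 carbinols in one step. The tertiary hydroxyl of 18 is silylated first (19), because a free C10 hydroxyl would close a tetrahydrofuran onto C13 once a leaving group is there.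

**Key cut (18 ⇒ 17).** The C10–C11 bond of bicyclic lactone 18 is cut to the methyl ketone and the unsaturated lactone of 17. This is the only ring bond whose two ends are both fully substituted, so forming it last creates both difficult stereocentres in one step. An open-chain (E)-enoate with a silyl ether at C7 was weighed first and set aside. Its two chair transition states (enoate arm equatorial with methyl axial, or the reverse) differ little, because the vinylic hydrogen on C12 exerts almost no allylic strain, so C11 would rest on a small energy difference. In lactone 17 the enoate is necessarily Z and the ketone chain hangs from C7 of the lactone ring, so it can reach C11 only across one face. The forward reaction asks for ketyl addition to a β,β-disubstituted acceptor and for the ketyl oxygen to end trans to the C12 arm.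

**Lactone (17 ⇒ 16 ⇒ 15 ⇒ 13 + 14).** The ketone of 17 is carried as the terminal alkene of 16 and unveiled by Wacker oxidation, so it is absent during the Grignard and olefination steps. Lactone 16 is cut at C11=C12 and O7–C13 to phosphonoacetate 15, made from β-hydroxy ketone 13 and diethylphosphonoacetic acid 14. The ring closure costs no more steps than an intermolecular olefination plus silylation and fixes the enoate geometry.

**Aldol (13 ⇒ 12 ⇒ 11 ⇒ 7 + 8; 7 ⇒ 4 + 5; 4 ⇒ 1).** The C6–C7 bond is cut by an auxiliary-controlled syn-aldol between imide 7 and pent-4-enal 8, giving 11 and then Weinreb amide 12. The (R)-benzyl oxazolidinone 5 gives C6 with the target configuration. The syn C7 epimer is the one whose oxygen lies cis to the future C12 arm. Imide 7 comes from acid 4, which is δ-valerolactone 1 after opening and silylation.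

## Roads not taken

**Alternative 1:** The angular C11 methyl is disconnected through a cyclopropane (bonds C11–CH2 and C6–CH2). In the forward step the zinc carbenoid from Et2Zn and CH2I2, held by the zinc alkoxide of the tertiary allylic alcohol in cyclohexenol A1, transfers CH2 to the C11=C6 alkene on the hydroxyl face to give bicyclo[4.1.0]heptanol A2. After oxidation at C7, reductive opening of the cyclopropyl ketone would unveil the methyl and a C6 enolate for the three-carbon arm.
- Merits: directed cyclopropanation is among the most dependable ways to place a carbon cis to a neighbouring carbinol. The C10/C11 relation is therefore more secure than in the chosen plan, where C10 rests on a conformational preference. The chain is present from the start.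
- Weak points: A1 must already hold C10 as one enantiomer, made by methyl addition to an enone under only remote control from C7. The three chain alkenes are also carbenoid acceptors, and the target alkene is trisubstituted and hindered. C6 is made last, by alkylating an enolate beside the new quaternary centre, where neither the site of trapping nor trans delivery is assured. The ring opening needs a reducing metal in the presence of the triene.
- Comparison: the chosen plan sets C6 first, where an auxiliary does it reliably, uses it to fix C11 covalently, and never exposes the triene to carbenoids. Against the stronger C10/C11 control of A2 it sets a fallback in which C10 is made by methyl addition to a ring ketone.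

**Alternative 2:** The C7=C2 alkene is cut by ring-closing metathesis. Second-generation Grubbs catalyst, (H2IMes)(PCy3)Cl2Ru=CHPh, would join the exocyclic methylene at C7 of diene A3 with its methacryloyl alkene, with loss of ethylene, to give bicyclo[5.4.0]undecenone A4, in which C1 is bonded to C3. Cleavage of C1–C3 would later free the formyl group and the hydroxypropyl arm.
- Merits: the ring puts the formyl carbon on the C6 side by necessity. On enal geometry A4 is better than the chosen plan, which must tell two bromines apart.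
- Weak points: metathesis between two 1,1-disubstituted alkenes, one an electron-poor enone, to a tetrasubstituted alkene is at the limit of ruthenium carbenes. The C1–C3 bond must then be broken by oxygen insertion on the alkyl side of an enone carbonyl, against the usual migratory preference, followed by redox adjustment. The chain is still missing, so the sp3–sp2 coupling is needed anyway. A3 presupposes C6, C10 and C11, so the stereotriad is not addressed.
- Comparison: the chosen plan solves the stereotriad and pays with a less certain enal construction. It sets two independent fallbacks for the enal against that, and the natural geometry (small formyl group beside branched C6) is expected to be the thermodynamic one.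

**Alternative 3:** The C6–C7 bond is cut. Zirconocene (formally divalent zirconium, from Cp2ZrCl2 and two equivalents of n-BuLi) would couple the vinyl group on C11 of enyne A5 with its methyl-capped alkyne to a zirconacyclopentene, closing the cyclohexane. Iodine would cleave both C–Zr bonds to give diiodide A6, with an iodomethyl group on C6 and an alkenyl iodide whose iodine is cis to C6.
- Merits: ring, enal geometry and two handles arise in one operation. The endgame would be shorter than in the chosen plan and the geometry is guaranteed by mechanism.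
- Weak points: A5 must already contain the adjacent fully substituted centres C10 and C11, made in an open chain, so the hardest part is moved and not solved. C6 is created next to a quaternary carbon whose two carbon substituents (methyl and a chain CH2) differ little, so induction should be low. The C5 iodide is β-branched beside a quaternary carbon, which slows the two-carbon extension.
- Comparison: the chosen plan is longer after ring closure, but it makes the C10–C11 bond and both its stereocentres in the ring-forming step under control of an aldol-derived centre. The advantage of A6 in geometry and step count at the end is real.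

Key step: step 9

## Route

Step 1
Reactants: 1 δ-valerolactone
Product: 4 5-(tert-butyldiphenylsilyloxy)pentanoic acid, via sodium 5-hydroxypentanoate 2 (not isolated), via bis-silyl ester 3 (not isolated)
Conditions: NaOH, MeOH/H2O, 60 °C, evaporate; TBDPSCl, imidazole, DMF, rt; K2CO3, MeOH/THF/H2O, rt; acidic work-up (pH 4)
Reagents that add atoms: sodium hydroxide, [Na+].[OH-]; tert-butyldiphenylsilyl chloride, CC(C)(C)[Si](Cl)(c1ccccc1)c1ccccc1
Why: Saponification opens the lactone, both oxygens are silylated, and carbonate methanolysis cleaves only the labile silyl ester (standard hydroxy-acid protection).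

Step 2
Reactants: 4 5-(tert-butyldiphenylsilyloxy)pentanoic acid; 5 (R)-4-benzyl-2-oxazolidinone
Product: 7 (R)-4-benzyl-3-[5-(tert-butyldiphenylsilyloxy)pentanoyl]oxazolidin-2-one, via mixed pivalic anhydride 6 (not isolated)
Conditions: PivCl, Et3N, THF, −20 °C; then 5, LiCl, −20 °C → rt
Reagents that add atoms: none
Why: Mixed-anhydride N-acylation of the oxazolidinone; LiCl/Et3N activates the auxiliary, and the hindered pivaloyl carbonyl directs attack to the desired acyl group.

Step 3
Reactants: 7 (R)-4-benzyl-3-[5-(tert-butyldiphenylsilyloxy)pentanoyl]oxazolidin-2-one; 8 pent-4-enal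
Product: 11 (R)-4-benzyl-3-[(2R,3S)-2-[3-(tert-butyldiphenylsilyloxy)propyl]-3-hydroxyhept-6-enoyl]oxazolidin-2-one, via boron enolate 9 (not isolated), via boron aldolate 10 (not isolated)
Conditions: Bu2BOTf, Et3N, CH2Cl2, 0 °C; then 8, −78 → 0 °C; then pH 7 buffer, MeOH, 30% H2O2, 0 °C
Reagents that add atoms: none
Why: Evans boron syn-aldol: the (Z)-enolate reacts through a Zimmerman–Traxler chair on the face away from the benzyl group. This sets C6 as in the target and the C7 carbinol syn to it.

Step 4
Reactants: 11 (R)-4-benzyl-3-[(2R,3S)-2-[3-(tert-butyldiphenylsilyloxy)propyl]-3-hydroxyhept-6-enoyl]oxazolidin-2-one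
Product: 12 (2R,3S)-2-[3-(tert-butyldiphenylsilyloxy)propyl]-3-hydroxy-N-methoxy-N-methylhept-6-enamide
Conditions: MeNH(OMe)·HCl, AlMe3, CH2Cl2, −20 → 0 °C
Reagents that add atoms: N,O-dimethylhydroxylamine hydrochloride, CNOC.Cl
Why: Aluminium-amide transamination to the Weinreb amide; the free β-hydroxyl binds aluminium and directs attack to the exocyclic carbonyl, and the auxiliary is recovered.

Step 5
Reactants: 12 (2R,3S)-2-[3-(tert-butyldiphenylsilyloxy)propyl]-3-hydroxy-N-methoxy-N-methylhept-6-enamide
Product: 13 (3R,4S)-3-[3-(tert-butyldiphenylsilyloxy)propyl]-4-hydroxyoct-7-en-2-one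
Conditions: MeMgBr (3 equiv), THF, −20 → 0 °C; aq. NH4Cl
Reagents that add atoms: methylmagnesium bromide, C[Mg]Br
Why: Weinreb ketone synthesis; the chelated tetrahedral adduct stops at the ketone stage and releases the ketone only on quench, so C6 is not epimerised.

Step 6
Reactants: 13 (3R,4S)-3-[3-(tert-butyldiphenylsilyloxy)propyl]-4-hydroxyoct-7-en-2-one; 14 2-(diethoxyphosphoryl)acetic acid
Product: 15 (3R,4S)-3-[3-(tert-butyldiphenylsilyloxy)propyl]-2-oxooct-7-en-4-yl 2-(diethoxyphosphoryl)acetate
Conditions: DCC, DMAP (cat.), CH2Cl2, 0 °C → rt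
Reagents that add atoms: none
Why: Steglich esterification of the secondary alcohol under near-neutral conditions that avoid retro-aldol cleavage.

Step 7
Reactants: 15 (3R,4S)-3-[3-(tert-butyldiphenylsilyloxy)propyl]-2-oxooct-7-en-4-yl 2-(diethoxyphosphoryl)acetate
Product: 16 (5S,6S)-6-(but-3-en-1-yl)-5-[3-(tert-butyldiphenylsilyloxy)propyl]-4-methyl-5,6-dihydro-2H-pyran-2-one
Conditions: LiCl, i-Pr2NEt, MeCN, rt
Reagents that add atoms: none
Why: Intramolecular Horner–Wadsworth–Emmons olefination under Masamune–Roush conditions; the phosphonate is far more acidic than the ketone α-hydrogen and closes onto the methyl ketone. The six-membered ring makes the enoate Z by necessity.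

Step 8
Reactants: 16 (5S,6S)-6-(but-3-en-1-yl)-5-[3-(tert-butyldiphenylsilyloxy)propyl]-4-methyl-5,6-dihydro-2H-pyran-2-one
Product: 17 (5S,6S)-5-[3-(tert-butyldiphenylsilyloxy)propyl]-4-methyl-6-(3-oxobutyl)-5,6-dihydro-2H-pyran-2-one
Conditions: PdCl2 (10 mol %), CuCl (1 equiv), O2 (1 atm), DMF/H2O 7:1, rt
Reagents that add atoms: water, O
Why: Tsuji–Wacker oxidation: Markovnikov hydroxypalladation of the terminal alkene gives the methyl ketone, and the conjugated trisubstituted alkene is inert.

Step 9
Reactants: 17 (5S,6S)-5-[3-(tert-butyldiphenylsilyloxy)propyl]-4-methyl-6-(3-oxobutyl)-5,6-dihydro-2H-pyran-2-one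
Product: 18 (1S,5S,6S,9S)-9-[3-(tert-butyldiphenylsilyloxy)propyl]-6-hydroxy-5,6-dimethyl-2-oxabicyclo[3.3.1]nonan-3-one
Conditions: SmI2 (2.5 equiv), HMPA (10 equiv), t-BuOH (2 equiv), THF, −78 → −20 °C, slow addition of 17 (0.01 M)
Reagents that add atoms: none
Why: Electron transfer from divalent samarium, made more reducing by HMPA, to the methyl ketone gives a samarium-bound ketyl, a nucleophilic radical matched to the electron-poor β carbon C11 of the unsaturated lactone; it adds there, a second electron transfer turns the radical at C12 into a samarium enolate, and tert-butanol protonates it. The closest known reaction type is the SmI2 ketyl–olefin cyclisation onto α,β-unsaturated esters and lactones, which tolerates a quaternary acceptor carbon. The cyclohexane closes in the 6-exo-trig mode (C10 onto C11, with C12 outside the new ring) and gives a 2-oxabicyclo[3.3.1]nonanone. C11 is controlled by the tether: the ketone chain hangs from C7 of the lactone ring and can reach C11 only across the face it occupies, so the C12 arm ends cis-1,3 to the C7 oxygen, which with the aldol-derived C6/C7 relation is the target configuration. C10 is controlled in the chair-like closure by the samarium-bound oxygen taking the axial site antiperiplanar to the C11–C12 bond, where repulsion between ketyl oxygen and developing enolate is least; this also leaves the larger methyl group equatorial, away from the C6 side chain, and gives the hydroxyl trans to the C12 arm. The step needs ring closure to outrun simple reduction of the ketone and pinacol coupling (high dilution, tert-butanol as the only proton source); reduction at the enoate first would lead to the same C10–C11 bond. Translactonisation to the C10 oxygen is ruled out because that oxygen and the C12 arm are trans-diaxial in the bicycle.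

Step 10
Reactants: 18 (1S,5S,6S,9S)-9-[3-(tert-butyldiphenylsilyloxy)propyl]-6-hydroxy-5,6-dimethyl-2-oxabicyclo[3.3.1]nonan-3-one
Product: 19 (1S,5S,6S,9S)-9-[3-(tert-butyldiphenylsilyloxy)propyl]-5,6-dimethyl-6-(triethylsilyloxy)-2-oxabicyclo[3.3.1]nonan-3-one
Conditions: TESOTf, 2,6-lutidine, CH2Cl2, −40 °C → rt
Reagents that add atoms: triethylsilyl trifluoromethanesulfonate, CC[Si](CC)(CC)OS(=O)(=O)C(F)(F)F
Why: Silyl triflate silylation of the hindered tertiary alcohol; it is done before any leaving group exists at C13, because the free C10 hydroxyl would close a tetrahydrofuran.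

Step 11
Reactants: 19 (1S,5S,6S,9S)-9-[3-(tert-butyldiphenylsilyloxy)propyl]-5,6-dimethyl-6-(triethylsilyloxy)-2-oxabicyclo[3.3.1]nonan-3-one
Product: 20 (1S,2S,3S,4S)-2-[3-(tert-butyldiphenylsilyloxy)propyl]-3-(2-hydroxyethyl)-3,4-dimethyl-4-(triethylsilyloxy)cyclohexan-1-ol
Conditions: LiBH4, MeOH (1 equiv), THF, 0 °C → rt
Reagents that add atoms: none
Why: Borohydride reduction of the lactone to the diol frees the C13 and C7 carbinols together and leaves the silyl ethers intact.

Step 12
Reactants: 20 (1S,2S,3S,4S)-2-[3-(tert-butyldiphenylsilyloxy)propyl]-3-(2-hydroxyethyl)-3,4-dimethyl-4-(triethylsilyloxy)cyclohexan-1-ol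
Product: 21 (1S,2S,3S,4S)-2-[3-(tert-butyldiphenylsilyloxy)propyl]-3-(2-iodoethyl)-3,4-dimethyl-4-(triethylsilyloxy)cyclohexan-1-ol
Conditions: I2 (1.2 equiv), PPh3 (1.2 equiv), imidazole, CH2Cl2, 0 °C
Reagents that add atoms: iodine, II
Why: Appel-type iodination; the primary alcohol forms the alkoxyphosphonium ion and is displaced much faster than the hindered ring carbinol.

Step 13
Reactants: 21 (1S,2S,3S,4S)-2-[3-(tert-butyldiphenylsilyloxy)propyl]-3-(2-iodoethyl)-3,4-dimethyl-4-(triethylsilyloxy)cyclohexan-1-ol
Product: 22 (1S,2S,3S,4S)-3-[3-(tert-butyldiphenylsilyloxy)propyl]-2-(2-iodoethyl)-1,2-dimethyl-1-(triethylsilyloxy)-4-(trimethylsilyloxy)cyclohexane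
Conditions: TMSCl, imidazole, CH2Cl2, 0 °C → rt
Reagents that add atoms: chlorotrimethylsilane, C[Si](C)(C)Cl
Why: Temporary silylation removes the acidic hydroxyl before the organolithium step; the trimethylsilyl ether is later cleaved by carbonate methanolysis, which spares the other two silyl ethers.

Step 14
Reactants: 23 1-(trimethylsilyl)propyne; 24 geranyl bromide
Product: 26 (E)-(6,10-dimethylundeca-5,9-dien-1-yn-1-yl)trimethylsilane, via lithiated silylpropyne 25 (not isolated)
Conditions: n-BuLi, THF, −78 °C; then 24, −78 °C → rt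
Reagents that add atoms: none
Why: Propargylic lithiation and SN2 alkylation by the allylic bromide; the silyl group suppresses allenyl products and the geranyl E alkene is untouched.

Step 15
Reactants: 26 (E)-(6,10-dimethylundeca-5,9-dien-1-yn-1-yl)trimethylsilane
Product: 27 (E)-6,10-dimethylundeca-5,9-dien-1-yne
Conditions: K2CO3, MeOH, rt
Reagents that add atoms: none
Why: Methanolysis of the alkynyl C–Si bond (protiodesilylation).

Step 16
Reactants: 27 (E)-6,10-dimethylundeca-5,9-dien-1-yne
Product: 29 (1E,5E)-1-iodo-2,6,10-trimethylundeca-1,5,9-triene, via alkenylalane 28 (not isolated)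
Conditions: AlMe3 (2 equiv), Cp2ZrCl2 (0.25 equiv), CH2Cl2, 0 °C → rt; then I2, THF, −30 → 0 °C
Reagents that add atoms: trimethylaluminium, C[Al](C)C; iodine, II
Why: Negishi carboalumination adds methyl and aluminium syn across the alkyne with methyl on the internal carbon; iodinolysis with retention gives the E alkenyl iodide.

Step 17
Reactants: 22 (1S,2S,3S,4S)-3-[3-(tert-butyldiphenylsilyloxy)propyl]-2-(2-iodoethyl)-1,2-dimethyl-1-(triethylsilyloxy)-4-(trimethylsilyloxy)cyclohexane; 29 (1E,5E)-1-iodo-2,6,10-trimethylundeca-1,5,9-triene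
Product: 33 (1S,2S,3S,4S)-2-[3-(tert-butyldiphenylsilyloxy)propyl]-3,4-dimethyl-4-(triethylsilyloxy)-3-[(3E,7E)-4,8,12-trimethyltrideca-3,7,11-trien-1-yl]cyclohexan-1-ol, via alkyllithium 30 (not isolated), via borate complex 31 (not isolated), via coupled trimethylsilyl ether 32 (not isolated)
Conditions: t-BuLi (2.1 equiv), Et2O, −78 °C; B-methoxy-9-BBN, THF, −78 °C → rt; then 29, Pd(dppf)Cl2 (5 mol %), AsPh3, aq. K3PO4, DMF, rt; then K2CO3, MeOH, rt
Reagents that add atoms: none
Why: B-alkyl Suzuki–Miyaura coupling in its alkyllithium/B-methoxy-9-BBN variant: the borate transmetalates to the alkenylpalladium iodide and reductive elimination keeps the alkene geometry. Carbonate methanolysis then removes the trimethylsilyl group.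

Step 18
Reactants: 33 (1S,2S,3S,4S)-2-[3-(tert-butyldiphenylsilyloxy)propyl]-3,4-dimethyl-4-(triethylsilyloxy)-3-[(3E,7E)-4,8,12-trimethyltrideca-3,7,11-trien-1-yl]cyclohexan-1-ol
Product: 34 (2S,3S,4S)-2-[3-(tert-butyldiphenylsilyloxy)propyl]-3,4-dimethyl-4-(triethylsilyloxy)-3-[(3E,7E)-4,8,12-trimethyltrideca-3,7,11-trien-1-yl]cyclohexan-1-one
Conditions: Dess–Martin periodinane, NaHCO3, CH2Cl2, 0 °C → rt
Reagents that add atoms: none
Why: Buffered Dess–Martin oxidation of the secondary alcohol; the conditions do not epimerise C6 or touch the alkenes.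

Step 19
Reactants: 34 (2S,3S,4S)-2-[3-(tert-butyldiphenylsilyloxy)propyl]-3,4-dimethyl-4-(triethylsilyloxy)-3-[(3E,7E)-4,8,12-trimethyltrideca-3,7,11-trien-1-yl]cyclohexan-1-one
Product: 35 (1S,2S,3S)-3-[3-(tert-butyldiphenylsilyloxy)propyl]-4-(dibromomethylidene)-1,2-dimethyl-1-(triethylsilyloxy)-2-[(3E,7E)-4,8,12-trimethyltrideca-3,7,11-trien-1-yl]cyclohexane
Conditions: CBr4, PPh3, toluene, 80 °C
Reagents that add atoms: carbon tetrabromide, BrC(Br)(Br)Br
Why: Ramirez dibromo-olefination (first stage of the Corey–Fuchs sequence) applied to a ketone; the robust primary silyl ether and the hindered tertiary one are chosen to withstand the phosphorus bromide by-product.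

Step 20
Reactants: 35 (1S,2S,3S)-3-[3-(tert-butyldiphenylsilyloxy)propyl]-4-(dibromomethylidene)-1,2-dimethyl-1-(triethylsilyloxy)-2-[(3E,7E)-4,8,12-trimethyltrideca-3,7,11-trien-1-yl]cyclohexane
Product: 36 (1S,2S,3S,4Z)-4-(1-bromoethylidene)-3-[3-(tert-butyldiphenylsilyloxy)propyl]-1,2-dimethyl-1-(triethylsilyloxy)-2-[(3E,7E)-4,8,12-trimethyltrideca-3,7,11-trien-1-yl]cyclohexane
Conditions: MeZnCl (1.3 equiv), Pd(DPEphos)Cl2 (5 mol %), THF, 0 °C → rt
Reagents that add atoms: methylzinc chloride, C[Zn]Cl
Why: Site-selective Negishi mono-methylation of a 1,1-dibromoalkene: zerovalent palladium inserts into the less hindered C–Br bond, the one facing the C8 methylene. The remaining bromine is therefore cis to C6.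

Step 21
Reactants: 36 (1S,2S,3S,4Z)-4-(1-bromoethylidene)-3-[3-(tert-butyldiphenylsilyloxy)propyl]-1,2-dimethyl-1-(triethylsilyloxy)-2-[(3E,7E)-4,8,12-trimethyltrideca-3,7,11-trien-1-yl]cyclohexane
Product: 38 (2Z)-2-{(2R,3S,4S)-2-[3-(tert-butyldiphenylsilyloxy)propyl]-3,4-dimethyl-4-(triethylsilyloxy)-3-[(3E,7E)-4,8,12-trimethyltrideca-3,7,11-trien-1-yl]cyclohexylidene}propanal, via alkenyllithium 37 (not isolated)
Conditions: t-BuLi (2.2 equiv), Et2O, −78 °C; then DMF, −78 → 0 °C; aq. NH4Cl
Reagents that add atoms: N,N-dimethylformamide, CN(C)C=O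
Why: Lithium–bromine exchange and Bouveault formylation both proceed with retention at the alkenyl carbon, so the formyl group ends cis to C6 (Z enal).

Step 22
Reactants: 38 (2Z)-2-{(2R,3S,4S)-2-[3-(tert-butyldiphenylsilyloxy)propyl]-3,4-dimethyl-4-(triethylsilyloxy)-3-[(3E,7E)-4,8,12-trimethyltrideca-3,7,11-trien-1-yl]cyclohexylidene}propanal
Product: 39 iridal, (2Z)-2-{(2R,3S,4S)-4-hydroxy-2-(3-hydroxypropyl)-3,4-dimethyl-3-[(3E,7E)-4,8,12-trimethyltrideca-3,7,11-trien-1-yl]cyclohexylidene}propanal
Conditions: HF·pyridine, pyridine, THF, 0 °C → rt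
Reagents that add atoms: none
Why: Buffered fluoride desilylation removes the primary and the tertiary silyl ether together and is mild enough for the enal and the triene.

## Compound list

1 | δ-valerolactone (oxan-2-one) | O=C1CCCCO1 | starting material
2 | sodium 5-hydroxypentanoate | [Na+].[O-]C(=O)CCCCO | intermediate
3 | tert-butyldiphenylsilyl 5-(tert-butyldiphenylsilyloxy)pentanoate | CC(C)(C)[Si](OCCCCC(=O)O[Si](c1ccccc1)(c1ccccc1)C(C)(C)C)(c1ccccc1)c1ccccc1 | intermediate
4 | 5-(tert-butyldiphenylsilyloxy)pentanoic acid | CC(C)(C)[Si](OCCCCC(=O)O)(c1ccccc1)c1ccccc1 | intermediate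
5 | (R)-4-benzyl-2-oxazolidinone | O=C1N[C@H](Cc2ccccc2)CO1 | starting material
6 | 5-(tert-butyldiphenylsilyloxy)pentanoic pivalic anhydride | CC(C)(C)C(=O)OC(=O)CCCCO[Si](c1ccccc1)(c1ccccc1)C(C)(C)C | intermediate
7 | (R)-4-benzyl-3-[5-(tert-butyldiphenylsilyloxy)pentanoyl]oxazolidin-2-one | CC(C)(C)[Si](OCCCCC(=O)N1[C@H](Cc2ccccc2)COC1=O)(c1ccccc1)c1ccccc1 | intermediate
8 | pent-4-enal | C=CCCC=O | starting material
9 | (Z)-dibutylboron enolate of 7 (O–B and the alkyl chain cis) | CCCCB(CCCC)O/C(=C\CCCO[Si](c1ccccc1)(c1ccccc1)C(C)(C)C)N1[C@H](Cc2ccccc2)COC1=O | intermediate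
10 | O-dibutylboryl derivative of aldol 11 | O=C([C@H](CCCO[Si](c1ccccc1)(c1ccccc1)C(C)(C)C)[C@@H](OB(CCCC)CCCC)CCC=C)N1[C@H](Cc2ccccc2)COC1=O | intermediate
11 | (R)-4-benzyl-3-[(2R,3S)-2-[3-(tert-butyldiphenylsilyloxy)propyl]-3-hydroxyhept-6-enoyl]oxazolidin-2-one | O=C([C@H](CCCO[Si](c1ccccc1)(c1ccccc1)C(C)(C)C)[C@@H](O)CCC=C)N1[C@H](Cc2ccccc2)COC1=O | intermediate
12 | (2R,3S)-2-[3-(tert-butyldiphenylsilyloxy)propyl]-3-hydroxy-N-methoxy-N-methylhept-6-enamide | CON(C)C(=O)[C@H](CCCO[Si](c1ccccc1)(c1ccccc1)C(C)(C)C)[C@@H](O)CCC=C | intermediate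
13 | (3R,4S)-3-[3-(tert-butyldiphenylsilyloxy)propyl]-4-hydroxyoct-7-en-2-one | CC(=O)[C@H](CCCO[Si](c1ccccc1)(c1ccccc1)C(C)(C)C)[C@@H](O)CCC=C | intermediate
14 | 2-(diethoxyphosphoryl)acetic acid | CCOP(=O)(CC(=O)O)OCC | starting material
15 | (3R,4S)-3-[3-(tert-butyldiphenylsilyloxy)propyl]-2-oxooct-7-en-4-yl 2-(diethoxyphosphoryl)acetate | CC(=O)[C@H](CCCO[Si](c1ccccc1)(c1ccccc1)C(C)(C)C)[C@@H](OC(=O)CP(=O)(OCC)OCC)CCC=C | intermediate
16 | (5S,6S)-6-(but-3-en-1-yl)-5-[3-(tert-butyldiphenylsilyloxy)propyl]-4-methyl-5,6-dihydro-2H-pyran-2-one | O=C1C=C(C)[C@H](CCCO[Si](c2ccccc2)(c2ccccc2)C(C)(C)C)[C@@H](O1)CCC=C | intermediate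
17 | (5S,6S)-5-[3-(tert-butyldiphenylsilyloxy)propyl]-4-methyl-6-(3-oxobutyl)-5,6-dihydro-2H-pyran-2-one | O=C1C=C(C)[C@H](CCCO[Si](c2ccccc2)(c2ccccc2)C(C)(C)C)[C@@H](O1)CCC(C)=O | intermediate
18 | (1S,5S,6S,9S)-9-[3-(tert-butyldiphenylsilyloxy)propyl]-6-hydroxy-5,6-dimethyl-2-oxabicyclo[3.3.1]nonan-3-one | O=C2C[C@@]1(C)[C@H](CCCO[Si](c3ccccc3)(c3ccccc3)C(C)(C)C)[C@@H](O2)CC[C@]1(C)O | intermediate
19 | (1S,5S,6S,9S)-9-[3-(tert-butyldiphenylsilyloxy)propyl]-5,6-dimethyl-6-(triethylsilyloxy)-2-oxabicyclo[3.3.1]nonan-3-one | O=C2C[C@@]1(C)[C@H](CCCO[Si](c3ccccc3)(c3ccccc3)C(C)(C)C)[C@@H](O2)CC[C@]1(C)O[Si](CC)(CC)CC | intermediate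
20 | (1S,2S,3S,4S)-2-[3-(tert-butyldiphenylsilyloxy)propyl]-3-(2-hydroxyethyl)-3,4-dimethyl-4-(triethylsilyloxy)cyclohexan-1-ol | OCC[C@@]1(C)[C@H](CCCO[Si](c2ccccc2)(c2ccccc2)C(C)(C)C)[C@@H](O)CC[C@]1(C)O[Si](CC)(CC)CC | intermediate
21 | (1S,2S,3S,4S)-2-[3-(tert-butyldiphenylsilyloxy)propyl]-3-(2-iodoethyl)-3,4-dimethyl-4-(triethylsilyloxy)cyclohexan-1-ol | ICC[C@@]1(C)[C@H](CCCO[Si](c2ccccc2)(c2ccccc2)C(C)(C)C)[C@@H](O)CC[C@]1(C)O[Si](CC)(CC)CC | intermediate
22 | (1S,2S,3S,4S)-3-[3-(tert-butyldiphenylsilyloxy)propyl]-2-(2-iodoethyl)-1,2-dimethyl-1-(triethylsilyloxy)-4-(trimethylsilyloxy)cyclohexane | ICC[C@@]1(C)[C@H](CCCO[Si](c2ccccc2)(c2ccccc2)C(C)(C)C)[C@@H](O[Si](C)(C)C)CC[C@]1(C)O[Si](CC)(CC)CC | intermediate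
23 | 1-(trimethylsilyl)propyne | CC#C[Si](C)(C)C | starting material
24 | geranyl bromide, (E)-1-bromo-3,7-dimethylocta-2,6-diene | CC(C)=CCC/C(C)=C/CBr | starting material
25 | 3-lithio-1-(trimethylsilyl)propyne | [Li]CC#C[Si](C)(C)C | intermediate
26 | (E)-(6,10-dimethylundeca-5,9-dien-1-yn-1-yl)trimethylsilane | CC(C)=CCC/C(C)=C/CCC#C[Si](C)(C)C | intermediate
27 | (E)-6,10-dimethylundeca-5,9-dien-1-yne | CC(C)=CCC/C(C)=C/CCC#C | intermediate
28 | dimethyl[(1E,5E)-2,6,10-trimethylundeca-1,5,9-trien-1-yl]alane | CC(C)=CCC/C(C)=C/CC/C(C)=C/[Al](C)C | intermediate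
29 | (1E,5E)-1-iodo-2,6,10-trimethylundeca-1,5,9-triene | CC(C)=CCC/C(C)=C/CC/C(C)=C/I | intermediate
30 | alkyllithium from 22 (C–Li in place of C–I, otherwise unchanged) | [Li]CC[C@@]1(C)[C@H](CCCO[Si](c2ccccc2)(c2ccccc2)C(C)(C)C)[C@@H](O[Si](C)(C)C)CC[C@]1(C)O[Si](CC)(CC)CC | intermediate
31 | lithium B-methoxy-9-borabicyclo[3.3.1]nonane ate complex carrying the alkyl group of 30 on boron | [Li+].CO[B-]1(CC[C@@]2(C)[C@H](CCCO[Si](c3ccccc3)(c3ccccc3)C(C)(C)C)[C@@H](O[Si](C)(C)C)CC[C@]2(C)O[Si](CC)(CC)CC)C2CCCC1CCC2 | intermediate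
32 | (1S,2S,3S,4S)-3-[3-(tert-butyldiphenylsilyloxy)propyl]-1,2-dimethyl-1-(triethylsilyloxy)-2-[(3E,7E)-4,8,12-trimethyltrideca-3,7,11-trien-1-yl]-4-(trimethylsilyloxy)cyclohexane | CC(C)=CCC/C(C)=C/CC/C(C)=C/CC[C@@]1(C)[C@H](CCCO[Si](c2ccccc2)(c2ccccc2)C(C)(C)C)[C@@H](O[Si](C)(C)C)CC[C@]1(C)O[Si](CC)(CC)CC | intermediate
33 | (1S,2S,3S,4S)-2-[3-(tert-butyldiphenylsilyloxy)propyl]-3,4-dimethyl-4-(triethylsilyloxy)-3-[(3E,7E)-4,8,12-trimethyltrideca-3,7,11-trien-1-yl]cyclohexan-1-ol | CC(C)=CCC/C(C)=C/CC/C(C)=C/CC[C@@]1(C)[C@H](CCCO[Si](c2ccccc2)(c2ccccc2)C(C)(C)C)[C@@H](O)CC[C@]1(C)O[Si](CC)(CC)CC | intermediate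
34 | (2S,3S,4S)-2-[3-(tert-butyldiphenylsilyloxy)propyl]-3,4-dimethyl-4-(triethylsilyloxy)-3-[(3E,7E)-4,8,12-trimethyltrideca-3,7,11-trien-1-yl]cyclohexan-1-one | CC(C)=CCC/C(C)=C/CC/C(C)=C/CC[C@@]1(C)[C@H](CCCO[Si](c2ccccc2)(c2ccccc2)C(C)(C)C)C(=O)CC[C@]1(C)O[Si](CC)(CC)CC | intermediate
35 | (1S,2S,3S)-3-[3-(tert-butyldiphenylsilyloxy)propyl]-4-(dibromomethylidene)-1,2-dimethyl-1-(triethylsilyloxy)-2-[(3E,7E)-4,8,12-trimethyltrideca-3,7,11-trien-1-yl]cyclohexane | CC(C)=CCC/C(C)=C/CC/C(C)=C/CC[C@@]1(C)[C@H](CCCO[Si](c2ccccc2)(c2ccccc2)C(C)(C)C)C(=C(Br)Br)CC[C@]1(C)O[Si](CC)(CC)CC | intermediate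
36 | (1S,2S,3S,4Z)-4-(1-bromoethylidene)-3-[3-(tert-butyldiphenylsilyloxy)propyl]-1,2-dimethyl-1-(triethylsilyloxy)-2-[(3E,7E)-4,8,12-trimethyltrideca-3,7,11-trien-1-yl]cyclohexane (bromine cis to C6) | CC(C)=CCC/C(C)=C/CC/C(C)=C/CC[C@@]1(C)[C@H](CCCO[Si](c2ccccc2)(c2ccccc2)C(C)(C)C)/C(=C(/C)Br)CC[C@]1(C)O[Si](CC)(CC)CC | intermediate
37 | alkenyllithium from 36 (C–Li in place of C–Br, lithium cis to C6) | CC(C)=CCC/C(C)=C/CC/C(C)=C/CC[C@@]1(C)[C@H](CCCO[Si](c2ccccc2)(c2ccccc2)C(C)(C)C)/C(=C(/C)[Li])CC[C@]1(C)O[Si](CC)(CC)CC | intermediate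
38 | (2Z)-2-{(2R,3S,4S)-2-[3-(tert-butyldiphenylsilyloxy)propyl]-3,4-dimethyl-4-(triethylsilyloxy)-3-[(3E,7E)-4,8,12-trimethyltrideca-3,7,11-trien-1-yl]cyclohexylidene}propanal | CC(C)=CCC/C(C)=C/CC/C(C)=C/CC[C@@]1(C)[C@H](CCCO[Si](c2ccccc2)(c2ccccc2)C(C)(C)C)/C(=C(/C)C=O)CC[C@]1(C)O[Si](CC)(CC)CC | intermediate
39 | iridal, (2Z)-2-{(2R,3S,4S)-4-hydroxy-2-(3-hydroxypropyl)-3,4-dimethyl-3-[(3E,7E)-4,8,12-trimethyltrideca-3,7,11-trien-1-yl]cyclohexylidene}propanal | CC(C)=CCC/C(C)=C/CC/C(C)=C/CC[C@@]1(C)[C@H](CCCO)/C(=C(/C)C=O)CC[C@]1(C)O | target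

## Step count and least certain steps

Total: 22 steps. Longest linear sequence: 19 steps (steps 1–13 and 17–22); the alkenyl iodide branch (steps 14–16) joins at step 17.

**Step 9 (key step).** Two things may go wrong. Ring closure between two fully substituted carbons may be outrun by simple reduction of the ketone or by conjugate reduction of the lactone. Facial selectivity at the ketyl carbon may also be poor if the ligand-laden samarium alkoxide avoids the axial site beside the C6 side chain. The fallback sets out from 16. Johnson–Lemieux cleavage of the terminal alkene (OsO4 cat., NaIO4, 2,6-lutidine, dioxane/H2O) gives the aldehyde lactone F1. Its less hindered aldehyde ketyl (SmI2, t-BuOH, THF, −78 °C) closes the same C10–C11 bond to the secondary carbinol F2, whose C10 configuration does not matter. Dess–Martin oxidation gives the ring ketone F3. MeMgBr with CeCl3 at −78 °C then adds to the ketone from the equatorial direction, away from the axial C6 side chain and in preference to the lactone, to give 18. C10 is then set by steric approach control, not in the radical step.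

**Step 20.** Site selectivity of oxidative addition may be lost, because both C–Br bonds are flanked by ring carbons, and over-methylation to the isopropylidene compound may compete. The fallback sets out from 35 and reverses the order of the two substitutions. One equivalent of n-BuLi at −105 °C in THF/Et2O/pentane, with a slight excess of 35 so that the bromolithium carbenoids can equilibrate, should favour the bromolithium carbenoid F4, with the small lithium at the crowded site cis to C6. DMF gives the α-bromo enal F5 (formyl cis to C6, bromine cis to C8). Suzuki methylation of this activated bromide with trimethylboroxine, Pd(PPh3)4 and K2CO3 returns to the route at 38.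

**Step 19.** The ylide may fail to add to the hindered, enolisable ketone, enolisation may epimerise C6, and the phosphorus bromide by-product may attack a silyl ether. The fallback sets out from 34. Isopropenylmagnesium bromide with CeCl3 (small, weakly basic) gives the tertiary allylic alcohol F6. Babler–Dauben oxidative transposition with PCC (buffered with NaOAc) gives enal 38 together with its E isomer, the (2E)-enal F7. The Z isomer, with the small formyl group beside branched C6, is expected to be the more stable, and F7 is recycled by sensitised photoisomerisation. The route is rejoined at 38.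

**Step 7.** Base may trigger E1cB loss of the phosphonoacetate from the β-acyloxy ketone, or enolisation at C6 with epimerisation, in competition with ring closure. The fallback sets out from 11 and builds the lactone before the C11 methyl is present. Acetylation (Ac2O, DMAP) gives the acetate F8. KHMDS at −78 °C effects an intramolecular Claisen condensation onto the imide carbonyl, with release of auxiliary 5, to give the 4-hydroxy-dihydropyranone F9, whose enolate shields C6. Tf2O and Et3N give the enol triflate F10, and Me2CuLi replaces the triflate by methyl (addition–elimination) to return to the route at 16.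

## Further compounds

F1 | step 9 | (5S,6S)-5-[3-(tert-butyldiphenylsilyloxy)propyl]-4-methyl-6-(3-oxopropyl)-5,6-dihydro-2H-pyran-2-one | O=C1C=C(C)[C@H](CCCO[Si](c2ccccc2)(c2ccccc2)C(C)(C)C)[C@@H](O1)CCC=O
F2 | step 9 | (1S,5S,9S)-9-[3-(tert-butyldiphenylsilyloxy)propyl]-6-hydroxy-5-methyl-2-oxabicyclo[3.3.1]nonan-3-one (either C6 epimer) | O=C2C[C@@]1(C)[C@H](CCCO[Si](c3ccccc3)(c3ccccc3)C(C)(C)C)[C@@H](O2)CCC1O
F3 | step 9 | (1S,5S,9S)-9-[3-(tert-butyldiphenylsilyloxy)propyl]-5-methyl-2-oxabicyclo[3.3.1]nonane-3,6-dione | O=C2C[C@@]1(C)[C@H](CCCO[Si](c3ccccc3)(c3ccccc3)C(C)(C)C)[C@@H](O2)CCC1=O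
F4 | step 20 | bromolithium carbenoid from 35 (lithium cis to C6, bromine cis to C8) | CC(C)=CCC/C(C)=C/CC/C(C)=C/CC[C@@]1(C)[C@H](CCCO[Si](c2ccccc2)(c2ccccc2)C(C)(C)C)/C(=C(/Br)[Li])CC[C@]1(C)O[Si](CC)(CC)CC
F5 | step 20 | (2E)-2-bromo-2-cyclohexylideneacetaldehyde analogue of 38 (bromine in place of the C2 methyl, formyl cis to C6) | CC(C)=CCC/C(C)=C/CC/C(C)=C/CC[C@@]1(C)[C@H](CCCO[Si](c2ccccc2)(c2ccccc2)C(C)(C)C)/C(=C(/Br)C=O)CC[C@]1(C)O[Si](CC)(CC)CC
F6 | step 19 | 1-(prop-1-en-2-yl)cyclohexan-1-ol from 34 (isopropenyl and hydroxyl on C7, either epimer) | CC(C)=CCC/C(C)=C/CC/C(C)=C/CC[C@@]1(C)[C@H](CCCO[Si](c2ccccc2)(c2ccccc2)C(C)(C)C)C(O)(C(C)=C)CC[C@]1(C)O[Si](CC)(CC)CC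
F7 | step 19 | (2E) isomer of 38 (formyl cis to C8, methyl cis to C6) | CC(C)=CCC/C(C)=C/CC/C(C)=C/CC[C@@]1(C)[C@H](CCCO[Si](c2ccccc2)(c2ccccc2)C(C)(C)C)/C(=C(\C)C=O)CC[C@]1(C)O[Si](CC)(CC)CC
F8 | step 7 | (R)-4-benzyl-3-[(2R,3S)-3-acetoxy-2-[3-(tert-butyldiphenylsilyloxy)propyl]hept-6-enoyl]oxazolidin-2-one | O=C([C@H](CCCO[Si](c1ccccc1)(c1ccccc1)C(C)(C)C)[C@@H](OC(C)=O)CCC=C)N1[C@H](Cc2ccccc2)COC1=O
F9 | step 7 | (5R,6S)-6-(but-3-en-1-yl)-5-[3-(tert-butyldiphenylsilyloxy)propyl]-4-hydroxy-5,6-dihydro-2H-pyran-2-one | O=C1C=C(O)[C@H](CCCO[Si](c2ccccc2)(c2ccccc2)C(C)(C)C)[C@@H](O1)CCC=C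
F10 | step 7 | (5R,6S)-6-(but-3-en-1-yl)-5-[3-(tert-butyldiphenylsilyloxy)propyl]-2-oxo-5,6-dihydro-2H-pyran-4-yl trifluoromethanesulfonate | O=C1C=C(OS(=O)(=O)C(F)(F)F)[C@H](CCCO[Si](c2ccccc2)(c2ccccc2)C(C)(C)C)[C@@H](O1)CCC=C
A1 | alternative 1 | cyclohex-2-en-1-ol with C10 hydroxyl and methyl, C7 tert-butyldimethylsilyloxy and the homofarnesyl chain on the alkene carbon C11 | CC(C)=CCC/C(C)=C/CC/C(C)=C/CCC1=C[C@@H](O[Si](C)(C)C(C)(C)C)CC[C@]1(C)O
A2 | alternative 1 | bicyclo[4.1.0]heptan-2-ol with the CH2 bridge cis to the C10 hydroxyl | CC(C)=CCC/C(C)=C/CC/C(C)=C/CC[C@@]12C[C@@H]1[C@@H](O[Si](C)(C)C(C)(C)C)CC[C@]2(C)O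
A3 | alternative 2 | cyclohexanol with an exocyclic methylene at C7 and a 5-methyl-4-oxohex-5-enyl chain on C6 | CC(C)(C)[Si](C)(C)OCC[C@@]1(C)[C@H](CCCC(=O)C(C)=C)C(=C)CC[C@]1(C)O
A4 | alternative 2 | bicyclo[5.4.0]undecenone with the tetrasubstituted C7=C2 alkene in the seven-membered ring | CC(C)(C)[Si](C)(C)OCC[C@@]1(C)[C@@H]2CCCC(=O)C(C)=C2CC[C@]1(C)O
A5 | alternative 3 | 1,7-enyne with vinyl on C11, triethylsilyloxy on C10 and a methyl-capped alkyne | CC(C)=CCC/C(C)=C/CC/C(C)=C/CC[C@@](C)(C=C)[C@](C)(CCC#CC)O[Si](CC)(CC)CC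
A6 | alternative 3 | cyclohexane with iodomethyl on C6 and a (1-iodoethylidene) group on C7, iodine cis to C6 | CC(C)=CCC/C(C)=C/CC/C(C)=C/CC[C@@]1(C)[C@H](CI)/C(=C(/C)I)CC[C@]1(C)O[Si](CC)(CC)CC
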